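Does the continuous tank, beta, beat the closed flask, gamma, when both get the same charge and the same 20 min, the tank's being a mean?

| flask | starting material | remark | time |
|---|---|---|---|
| violet | 0.92 M | run made earlier |  |
| amber | 0.46 M | run made earlier |  |
| red | 0.69 M | run made earlier |  |
| beta | 0.92 M | a single well-mixed tank run continuously and read at steady state, 20 min in it on average |  |
| gamma | 0.92 M | everything together in a closed stirred flask, run for 20 min | 20 min |

- violet (time / min: target / %): 1.00: 16.1; 3.00: 26.5; 6.00: 31.2; 8.00: 33.1; 12.0: 34.4
- amber (time / min: target / %): 2.00: 25.6; 5.00: 33.9; 10.0: 38.6; 15.0: 39.6; 20.0: 41.4
- red (time / min: target / %): 1.50: 22.5; 3.00: 27.3; 6.00: 34.6; 10.0: 34.8; 20.0: 37.0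

(each reading ± 1 percentage point)

- the stated concentrations are those of everything mixed, before any reaction; amounts are the same in each set-up
- the earlier runs were made in a closed, stirred flask
- a reading or a percentage of target counts all its forms, free or not

* the set-up with the highest amount of target at the outlet or at the end, in percent of the starting material put in ("none" if the first two lie within 2 percentage points) (beta / gamma / none)
* amount of target at the outlet or at the end, in percent of the starting material put in, beta
* amount of target at the outlet or at the end, in percent of the starting material put in, gamma

I climb the time scales from the fastest. In the violet run, with its last reading taken as the plateau, the gap to that plateau closes between the first two readings at 0.420 min⁻¹, a reading that carries the scatter, so target climbs on a time scale of about 2.38 min. Next comes the creep, which in violet is 1.3 percentage points between its last two readings, so I put gamma a little above 34.4 %. Then comes the holding time, and I name the turnovers, the Damköhler number, as that rate times the time held, 8.40.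

A first-order tank leaves a share of one over one plus the turnovers unconverted, 10.6 %, and I treat that as the correction to the flask. Against it, the tank runs at 0.0979 M of starting material, less than amber's charge, so I give the converted part amber's 41.4 % and get 37.0 %. That stands 2.6 points above violet's last reading, and with gamma put a little above that reading I expect the gap to lie within the margin of 2 points, so I commit to none.

The forecast says beta, with 41 % against 36 %: “Even so, beta is the better bet.”

The tank gives 36.4 % and the flask 35.4 %, so the answer is none.

    2 starting material → self-condensation product (k = 0.240 L mol⁻¹ min⁻¹)
    starting material + target ⇌ idle adduct, settled at all times (K = 0.460 L mol⁻¹)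
    starting material ⇌ third isomer (K = 1.90, k = 0.300 min⁻¹)
    starting material ⇌ isomer of the product (K = 12.0, k = 0.110 min⁻¹)
    starting material ⇌ target (K = 7.10, k = 0.270 min⁻¹)

The tank lands 4.6 points under the forecast, with 11.6 % of starting material at its outlet against my 10.6 %. For gamma, the same turnovers in a closed flask reckon to 0.0225 % left, and the flask holds more, at 4.87 %.

All runs come from a simulation on assumed constants; noise was put on by code.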